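**Plan**
- Retrosynthesis: the four O–CH3 bonds are cut first, then C1–C2 and C1'–C2' of the two rings B (twofold Dieckmann closure). Next come both C2–CH2 bonds at the central methylene (formaldehyde), the C2–C3 bonds (malonate homologation), C8a–C1 (carbonylation) and C4a–C4 (enolate arylation).
- Forward: ring A is bought as 2',6'-dimethoxyacetophenone. C4, C1 and C3/C2 are attached to it in that order, two such halves are joined through one CH2, and both rings B close last in one operation.
- Feature used: in each ring B the dione carbons C1 and C3 flank C2. C1 is bonded to aromatic C8a and can therefore start as an aryl ester. C4 is quaternary, so the C3 ketone enolises only toward C2, and both C2 atoms hang on the one central methylene.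
- Stereochemistry: the target has no stereocentre. The two stereocentres that arise transiently at the ester-bearing carbons of the methylene-bridged bis(β-keto ester) are uncontrolled and are erased by decarboxylation.

Key step: step 9

Assumption: the cyclic 1,3-diones of this route are written as the 3-hydroxy-1(4H)-naphthalenone enol tautomers used in the target SMILES; they are expected to equilibrate freely between enol forms.

**Route**

Step 1
Reactants: 1 2',6'-dimethoxyacetophenone
Product: 3 1-(4-bromo-2,6-dimethoxyphenyl)ethan-1-one, via arylboronate 2 (not isolated)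
Conditions: [Ir(OMe)(cod)]2 (1.5 mol %), 4,4'-di-tert-butyl-2,2'-bipyridine (3 mol %), B2pin2, THF, 80 °C; then CuBr2, MeOH/H2O (1:1), 80 °C
Reagents that add atoms: CuBr2, [Cu+2].[Br-].[Br-]; bis(pinacolato)diboron, CC1(C)OB(OC1(C)C)B1OC(C)(C)C(C)(C)O1 (boryl group of intermediate 2 only)
Why: Iridium-catalysed aromatic C–H borylation is governed by sterics and should functionalise only C4', the one ring C–H with no ortho substituent (para to the acetyl group, a position that electrophilic bromination cannot reach), and the boronate is then converted into the bromide by CuBr2 in the same flask (borylation–halogenation sequence).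

Step 2
Reactants: 3 1-(4-bromo-2,6-dimethoxyphenyl)ethan-1-one; 4 tert-butyl 2-bromo-2-methylpropanoate
Product: 6 tert-butyl 2-(4-acetyl-3,5-dimethoxyphenyl)-2-methylpropanoate, via zinc enolate 5 (not isolated)
Conditions: 4, Zn dust, THF, rt (forms BrZnC(CH3)2CO2t-Bu); then 3, Pd(dba)2 (2 mol %), P(t-Bu)3 (2 mol %), THF, rt → 50 °C
Reagents that add atoms: zinc, [Zn] (zinc atom of intermediate 5 only)
Why: Palladium-catalysed α-arylation of a zinc ester enolate (Reformatsky reagent) forms the aryl–C(CH3)2 bond under nearly neutral conditions, so the enolisable, doubly ortho-shielded aryl methyl ketone should be neither deprotonated nor attacked.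

Step 3
Reactants: 6 tert-butyl 2-(4-acetyl-3,5-dimethoxyphenyl)-2-methylpropanoate
Product: 7 tert-butyl 2-(4-acetyl-2-bromo-3,5-dimethoxyphenyl)-2-methylpropanoate
Conditions: NBS (1.0 equiv), MeCN, 0 °C → rt, dark
Reagents that add atoms: N-bromosuccinimide, O=C1CCC(=O)N1Br
Why: Electrophilic aromatic bromination has only two free, equivalent ring positions to choose from, each ortho to one methoxy group and para to the other, and NBS in MeCN without acid or radical initiator should favour this activated ring carbon over the α-carbon of the twisted acetyl group, while the first bromine and the adjacent quaternary carbon shield the ring against a second substitution.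

Step 4
Reactants: 7 tert-butyl 2-(4-acetyl-2-bromo-3,5-dimethoxyphenyl)-2-methylpropanoate
Product: 8 methyl 3-acetyl-6-(1-tert-butoxy-2-methyl-1-oxopropan-2-yl)-2,4-dimethoxybenzoate
Conditions: Pd(OAc)2 (5 mol %), n-BuP(1-adamantyl)2 (10 mol %), CO (10 bar), MeOH, Et3N, toluene, 110 °C
Reagents that add atoms: carbon monoxide, [C-]#[O+]; methanol, CO
Why: Palladium-catalysed methoxycarbonylation of an aryl bromide (Heck carbonylation: oxidative addition to zerovalent palladium, CO insertion, methanolysis of the acyl complex) is run with a bulky electron-rich monophosphine chosen for the doubly ortho-substituted bromide, and the tert-butyl ester and the ketone are inert to CO, MeOH and Et3N.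

Step 5
Reactants: 8 methyl 3-acetyl-6-(1-tert-butoxy-2-methyl-1-oxopropan-2-yl)-2,4-dimethoxybenzoate
Product: 9 2-[4-acetyl-3,5-dimethoxy-2-(methoxycarbonyl)phenyl]-2-methylpropanoic acid
Conditions: TFA, CH2Cl2, 0 °C → rt
Reagents that add atoms: none
Why: Acidolysis of the tert-butyl ester through the tert-butyl cation (loss of isobutene) frees the aliphatic acid, whereas the aryl methyl ester, which has no such pathway and is flanked by two ortho substituents, should stay intact.

Step 6
Reactants: 9 2-[4-acetyl-3,5-dimethoxy-2-(methoxycarbonyl)phenyl]-2-methylpropanoic acid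
Product: 11 tert-butyl 4-[4-acetyl-3,5-dimethoxy-2-(methoxycarbonyl)phenyl]-4-methyl-3-oxopentanoate, via acyl imidazolide 10 (not isolated)
Conditions: CDI, THF, rt; then mono-tert-butyl malonate pretreated with i-PrMgCl (2 equiv per malonate, THF, 0 °C), rt → 45 °C; cold aq. citric acid
Reagents that add atoms: mono-tert-butyl malonate, CC(C)(C)OC(=O)CC(=O)O; 1,1'-carbonyldiimidazole, O=C(n1ccnc1)n1ccnc1 (imidazolyl group of intermediate 10 only)
Why: In this Masamune–Brooks homologation the acyl imidazolide C-acylates the magnesium enolate of the malonate half-ester and the adduct loses CO2 to give the β-keto ester, which creates C2 as by far the most acidic C–H of the molecule without touching the acetyl group or the aryl ester.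

Step 7
Reactants: 11 tert-butyl 4-[4-acetyl-3,5-dimethoxy-2-(methoxycarbonyl)phenyl]-4-methyl-3-oxopentanoate (two equivalents)
Product: 13 di-tert-butyl 2,4-bis{2-[4-acetyl-3,5-dimethoxy-2-(methoxycarbonyl)phenyl]-2-methylpropanoyl}pentanedioate (diastereomer mixture), via methylidene keto ester 12 (not isolated)
Conditions: 37% aq. CH2O (0.5 equiv), piperidine (10 mol %), EtOH, 0 °C → rt
Reagents that add atoms: formaldehyde, C=O
Why: Knoevenagel condensation of one β-keto ester with formaldehyde followed by Michael addition of a second one to the methylidene intermediate (the classical 2:1 condensation) runs under amine catalysis only at the doubly activated C2–H, so the acetyl methyl groups cannot compete, and the two new stereocentres form without control because step 8 removes them.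

Step 8
Reactants: 13 di-tert-butyl 2,4-bis{2-[4-acetyl-3,5-dimethoxy-2-(methoxycarbonyl)phenyl]-2-methylpropanoyl}pentanedioate
Product: 15 dimethyl 6,6'-(2,8-dimethyl-3,7-dioxononane-2,8-diyl)bis(3-acetyl-2,4-dimethoxybenzoate), via bis(keto acid) 14 (not isolated)
Conditions: TFA, CH2Cl2, rt; evaporate; toluene, 90 °C
Reagents that add atoms: none
Why: Acidolysis of both tert-butyl esters and thermal decarboxylation of the β-keto acids through the cyclic six-membered transition state leave the 1,5-diketone, which cannot undergo aldol ring closure because both outer α-carbons are quaternary.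

Step 9
Reactants: 15 dimethyl 6,6'-(2,8-dimethyl-3,7-dioxononane-2,8-diyl)bis(3-acetyl-2,4-dimethoxybenzoate)
Product: 17 2,2'-methylenebis(7-acetyl-3-hydroxy-6,8-dimethoxy-4,4-dimethylnaphthalen-1(4H)-one), via monocyclised keto ester 16 (not isolated)
Conditions: NaN(SiMe3)2 (6 equiv), THF (0.02 M), −78 °C → rt, then 40 °C; aq. HCl
Reagents that add atoms: none
Why: Excess NaN(SiMe3)2 turns all four ketones into enolates, so that the hindered aryl esters are the only electrophiles left; each C3 ketone can enolise only toward C2 because C4 is quaternary, and each C2 enolate adds to the ester carbonyl on C8a of its own ring A, methoxide leaves and the new 2-alkyl-1,3-dione is deprotonated at once, which makes the closure irreversible. The closest known reaction type is the Dieckmann-type (intramolecular Claisen) acylation of a ketone enolate by an ortho aryl ester to a cyclic 1,3-dione, here run twice on one chain. Each ring B closes in the 6-exo-trig mode, the first closure giving 16 and the second 17. No stereocentre is formed. The selectivity needed is site selectivity of acylation: reaction of a C2 enolate with the ester of the other half would need an eight-membered ring, the acetyl enolates are meta to the esters and cannot reach them, and any enol lactone from O-acylation should be reopened by the liberated methoxide and funnelled to the C-acylated dione enolate.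

Step 10
Reactants: 17 2,2'-methylenebis(7-acetyl-3-hydroxy-6,8-dimethoxy-4,4-dimethylnaphthalen-1(4H)-one)
Product: 18 2,2'-methylenebis(7-acetyl-3,6,8-trihydroxy-4,4-dimethylnaphthalen-1(4H)-one) (CNP0295164.0)
Conditions: BCl3 (1 M in CH2Cl2, 12 equiv), CH2Cl2, −78 °C → rt; then H2O
Reagents that add atoms: none
Why: BCl3 cleaves aryl methyl ethers ortho to carbonyl groups through six-membered boron chelates followed by SN2 attack of chloride on the methyl group, and here each methoxy has its own carbonyl partner (C8–OMe the C1 ketone, C6–OMe the acetyl group), so all four should fall while the enolised 1,3-diones are only held as boron chelates until aqueous work-up.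

**Compound list**
1 | 2',6'-dimethoxyacetophenone | CC(=O)c1c(OC)cccc1OC | starting material
2 | 1-[2,6-dimethoxy-4-(4,4,5,5-tetramethyl-1,3,2-dioxaborolan-2-yl)phenyl]ethan-1-one | CC(=O)c1c(OC)cc(cc1OC)B1OC(C)(C)C(C)(C)O1 | intermediate (not isolated)
3 | 1-(4-bromo-2,6-dimethoxyphenyl)ethan-1-one | CC(=O)c1c(OC)cc(Br)cc1OC | intermediate
4 | tert-butyl 2-bromo-2-methylpropanoate | CC(C)(C)OC(=O)C(C)(C)Br | starting material
5 | bromo(1-tert-butoxy-2-methyl-1-oxopropan-2-yl)zinc (Reformatsky reagent) | CC(C)(C)OC(=O)C(C)(C)[Zn]Br | intermediate (not isolated)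
6 | tert-butyl 2-(4-acetyl-3,5-dimethoxyphenyl)-2-methylpropanoate | CC(=O)c1c(OC)cc(cc1OC)C(C)(C)C(=O)OC(C)(C)C | intermediate
7 | tert-butyl 2-(4-acetyl-2-bromo-3,5-dimethoxyphenyl)-2-methylpropanoate | CC(=O)c1c(OC)cc(C(C)(C)C(=O)OC(C)(C)C)c(Br)c1OC | intermediate
8 | methyl 3-acetyl-6-(1-tert-butoxy-2-methyl-1-oxopropan-2-yl)-2,4-dimethoxybenzoate | COC(=O)c1c(OC)c(C(C)=O)c(OC)cc1C(C)(C)C(=O)OC(C)(C)C | intermediate
9 | 2-[4-acetyl-3,5-dimethoxy-2-(methoxycarbonyl)phenyl]-2-methylpropanoic acid | COC(=O)c1c(OC)c(C(C)=O)c(OC)cc1C(C)(C)C(=O)O | intermediate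
10 | methyl 3-acetyl-6-[1-(1H-imidazol-1-yl)-2-methyl-1-oxopropan-2-yl]-2,4-dimethoxybenzoate | COC(=O)c1c(OC)c(C(C)=O)c(OC)cc1C(C)(C)C(=O)n1ccnc1 | intermediate (not isolated)
11 | tert-butyl 4-[4-acetyl-3,5-dimethoxy-2-(methoxycarbonyl)phenyl]-4-methyl-3-oxopentanoate | COC(=O)c1c(OC)c(C(C)=O)c(OC)cc1C(C)(C)C(=O)CC(=O)OC(C)(C)C | intermediate
12 | tert-butyl 4-[4-acetyl-3,5-dimethoxy-2-(methoxycarbonyl)phenyl]-4-methyl-2-methylidene-3-oxopentanoate | COC(=O)c1c(OC)c(C(C)=O)c(OC)cc1C(C)(C)C(=O)C(=C)C(=O)OC(C)(C)C | intermediate (not isolated)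
13 | di-tert-butyl 2,4-bis{2-[4-acetyl-3,5-dimethoxy-2-(methoxycarbonyl)phenyl]-2-methylpropanoyl}pentanedioate (mixture of meso and racemic diastereomers, configuration not controlled) | COC(=O)c1c(OC)c(C(C)=O)c(OC)cc1C(C)(C)C(=O)C(C(=O)OC(C)(C)C)CC(C(=O)OC(C)(C)C)C(=O)C(C)(C)c1cc(OC)c(C(C)=O)c(OC)c1C(=O)OC | intermediate
14 | 2,4-bis{2-[4-acetyl-3,5-dimethoxy-2-(methoxycarbonyl)phenyl]-2-methylpropanoyl}pentanedioic acid (diastereomer mixture) | COC(=O)c1c(OC)c(C(C)=O)c(OC)cc1C(C)(C)C(=O)C(C(=O)O)CC(C(=O)O)C(=O)C(C)(C)c1cc(OC)c(C(C)=O)c(OC)c1C(=O)OC | intermediate (not isolated)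
15 | dimethyl 6,6'-(2,8-dimethyl-3,7-dioxononane-2,8-diyl)bis(3-acetyl-2,4-dimethoxybenzoate) | COC(=O)c1c(OC)c(C(C)=O)c(OC)cc1C(C)(C)C(=O)CCCC(=O)C(C)(C)c1cc(OC)c(C(C)=O)c(OC)c1C(=O)OC | intermediate (key-step precursor)
16 | methyl 3-acetyl-6-[5-(7-acetyl-3-hydroxy-6,8-dimethoxy-4,4-dimethyl-1-oxo-1,4-dihydronaphthalen-2-yl)-2-methyl-3-oxopentan-2-yl]-2,4-dimethoxybenzoate | CC(=O)c1c(OC)cc2c(c1OC)C(=O)C(CCC(=O)C(C)(C)c1cc(OC)c(C(C)=O)c(OC)c1C(=O)OC)=C(O)C2(C)C | intermediate (not isolated)
17 | 2,2'-methylenebis(7-acetyl-3-hydroxy-6,8-dimethoxy-4,4-dimethylnaphthalen-1(4H)-one) | CC(=O)c1c(OC)cc2c(c1OC)C(=O)C(CC1=C(O)C(C)(C)c3cc(OC)c(C(C)=O)c(OC)c3C1=O)=C(O)C2(C)C | intermediate (key-step product)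
18 | 2,2'-methylenebis(7-acetyl-3,6,8-trihydroxy-4,4-dimethylnaphthalen-1(4H)-one) | CC(=O)c1c(O)cc2c(c1O)C(=O)C(CC1=C(O)C(C)(C)c3cc(O)c(C(C)=O)c(O)c3C1=O)=C(O)C2(C)C | target

**Count and risks**

Total step count: 10. Longest linear sequence: 10 steps (1 → 18).

Steps most likely to fail:

Step 4. Oxidative addition and CO insertion at a bromide flanked by a methoxy group and a quaternary carbon may be too slow, so that reduction of the C–Br bond or simple non-conversion takes over. The fallback sets out from bromide 7 and replaces palladium by an organolithium carboxylation. The acetyl group is first masked as its lithium enolate with LiN(SiMe3)2 (THF, −78 °C). Bromine–lithium exchange with t-BuLi (−100 °C) and a CO2 quench should then give 3-acetyl-6-(1-tert-butoxy-2-methyl-1-oxopropan-2-yl)-2,4-dimethoxybenzoic acid F1. Methylation with MeI and K2CO3 in DMF comes back to the route at 8.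

Step 9. The second ring closure may stall on the hindered ester of the mono-cyclised intermediate, or intermolecular Claisen and aldol condensation of the polyenolate may compete with cyclisation. The fallback sets out from β-keto ester 11 and closes ring B before the halves are joined. TFA and then heat should give methyl 3-acetyl-2,4-dimethoxy-6-(2-methyl-3-oxobutan-2-yl)benzoate F2. Dieckmann closure with NaN(SiMe3)2 in THF should give 7-acetyl-3-hydroxy-6,8-dimethoxy-4,4-dimethylnaphthalen-1(4H)-one F3. Two molecules of F3 are then condensed with formaldehyde (0.5 equiv, EtOH, rt; Knoevenagel–Michael 2:1 condensation of a cyclic 1,3-dione), which comes back to the route at 17.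

Step 3. Substitution next to the quaternary carbon may be so slow that α-bromination of the acetyl group or acid-induced loss of the tert-butyl ester competes. The fallback sets out from bromo ketone 3 and puts the carboxyl carbon on the ring before the quaternary carbon is made. Rieche formylation (Cl2CHOMe, TiCl4, CH2Cl2, 0 °C) next to the bromine should give 3-acetyl-6-bromo-2,4-dimethoxybenzaldehyde F4. Pinnick oxidation (NaClO2, NaH2PO4, 2-methyl-2-butene, t-BuOH/H2O) should give 3-acetyl-6-bromo-2,4-dimethoxybenzoic acid F5. MeI and K2CO3 in DMF should give methyl 3-acetyl-6-bromo-2,4-dimethoxybenzoate F6. Palladium-catalysed arylation of zinc enolate 5 with F6 (Pd(dba)2, P(t-Bu)3, THF) then comes back to the route at 8, so steps 3 and 4 are both bypassed.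

**Further compounds**
F1 | step 4 | 3-acetyl-6-(1-tert-butoxy-2-methyl-1-oxopropan-2-yl)-2,4-dimethoxybenzoic acid | OC(=O)c1c(OC)c(C(C)=O)c(OC)cc1C(C)(C)C(=O)OC(C)(C)C
F2 | step 9 | methyl 3-acetyl-2,4-dimethoxy-6-(2-methyl-3-oxobutan-2-yl)benzoate | COC(=O)c1c(OC)c(C(C)=O)c(OC)cc1C(C)(C)C(C)=O
F3 | step 9 | 7-acetyl-3-hydroxy-6,8-dimethoxy-4,4-dimethylnaphthalen-1(4H)-one | CC(=O)c1c(OC)cc2c(c1OC)C(=O)C=C(O)C2(C)C
F4 | step 3 | 3-acetyl-6-bromo-2,4-dimethoxybenzaldehyde | O=Cc1c(OC)c(C(C)=O)c(OC)cc1Br
F5 | step 3 | 3-acetyl-6-bromo-2,4-dimethoxybenzoic acid | OC(=O)c1c(OC)c(C(C)=O)c(OC)cc1Br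
F6 | step 3 | methyl 3-acetyl-6-bromo-2,4-dimethoxybenzoate | COC(=O)c1c(OC)c(C(C)=O)c(OC)cc1Br
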